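**Assumption:** (2R)-2-methylbutanoic acid is bought as the single enantiomer; ring positions are labelled with eudesmane numbering (C3 = CH–O-acyl, C4 = C(Me)OAc, C5/C10 = ring fusion, C7 = isopropylidene carbon, C8 = ketone). The route is a paper design and has not been run.

## Retrosynthetic overview

1. Target ⇒ 3β,4α-diol-8-ketone: C4 acetate and C7=C11 alkene come from one acetylation/E1cB operation, the C3 ester from Steglich coupling with (2R)-2-methylbutanoic acid, C11–C13 from an acetone aldol at C7.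
2. Diol ketone ⇒ 4α-hydroxy-3,8-dione by hydroxyl-directed reduction of C3=O (sets C3).
3. Hydroxy-dione ⇒ acyclic (E)-1,2-dione/silyl enol ether: C4–C5 (ring A) and then C9–C10 (ring B) form in one Cu(II)-bis(oxazoline)-catalysed Prins/cation–olefin cascade (sets C4, C5, C10).
4. Acyclic dione ⇒ trione ⇒ ketal Claisen of a 2-methylallylic alcohol with 3,3-dimethoxybutan-2-one (sets the E-alkene); the alcohol comes from a Grignard addition to methacrolein.

## Route

**Step 1**
Reactants: 1 2-(2-bromoethyl)-2-methyl-1,3-dioxolane; 2 methacrolein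
Product: 4 (±)-2-methyl-5-(2-methyl-1,3-dioxolan-2-yl)pent-1-en-3-ol, via Grignard reagent 3 (not isolated)
Conditions: Mg, THF, 25–30 °C; then 2, −78 → 0 °C; aqueous work-up
Reagents that add atoms: none
Why: Grignard 1,2-addition to the α-substituted enal; the dioxolane survives the organomagnesium below 30 °C, and the racemic carbinol centre is erased in step 2.

**Step 2**
Reactants: 4 (±)-2-methyl-5-(2-methyl-1,3-dioxolan-2-yl)pent-1-en-3-ol; 5 3,3-dimethoxybutan-2-one
Product: 9 (E)-6-methylundec-6-ene-2,3,10-trione, via mixed ketal 6 (not isolated), via allyl vinyl ether 7 (not isolated), via dione dioxolane 8 (not isolated)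
Conditions: 5 (4 equiv), EtCO2H (5 mol %), xylenes, 130 °C, MeOH distilled off; then THF, 1 M HCl, 23 °C
Reagents that add atoms: water O
Why: Ketal Claisen rearrangement (Johnson/Saucy–Marbet type): acid-catalysed exchange and loss of methanol give the 2-acetyl allyl vinyl ether, whose chair [3,3] shift with the side chain equatorial gives the E-trisubstituted alkene and the 1,2-dione; aqueous acid then removes the dioxolane, and no stereocentre remains.

**Step 3**
Reactants: 9 (E)-6-methylundec-6-ene-2,3,10-trione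
Product: 11 (E)-10-[(tert-butyldimethylsilyl)oxy]-6-methylundeca-6,10-diene-2,3-dione, via dilithium bis-enolate 10 (not isolated)
Conditions: LiHMDS (1.0 equiv), THF, −78 °C; LDA (1.1 equiv), −78 °C; TBSCl (1.05 equiv), DMPU, −78 → −40 °C; H2O
Reagents that add atoms: tert-butyldimethylsilyl chloride CC(C)(C)[Si](C)(C)Cl
Why: Dianion tactic with kinetic enolisation: the much more acidic 1,2-dione is parked as its chelated, weakly nucleophilic lithium enolate, LDA then makes the terminal enolate of the methyl ketone, only this more reactive enolate is O-silylated by one equivalent of TBSCl, and the quench returns the dione.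

**Step 4**
Reactants: 11 (E)-10-[(tert-butyldimethylsilyl)oxy]-6-methylundeca-6,10-diene-2,3-dione
Product: 13 (4aR,5S,8aR)-5-hydroxy-5,8a-dimethyloctahydronaphthalene-2,6(1H,3H)-dione, via silyloxocarbenium zwitterion 12 (not isolated)
Conditions: [Cu((S,S)-t-Bu-box)](SbF6)2 (20 mol %), (CF3)2CHOH (1.2 equiv), CH2Cl2, −40 °C, 11 added by syringe pump (final 2 mM); aq. NaHCO3
Reagents that add atoms: none
Why: Proposed new method: the Cu(II)-bis(oxazoline) binds the 1,2-dione as a planar s-cis chelate, and C5 of the E-alkene attacks the si face of the C4 ketone (the sense known for (S,S)-t-Bu-box–Cu pyruvate complexes) through a chair in which the chelate plane forces O4 equatorial and the C4 methyl axial (4S); the tertiary C10 cation is then trapped anti by C9 of the silyl enol ether in a chair–chair array (trans-decalin, 5R,10R), and HFIP takes the silyl group and protonates the copper alkoxide for turnover; closest known reaction types are Cu-box 1,2-dicarbonyl aldol/carbonyl-ene reactions, chiral-Lewis-acid α-keto-ester-initiated polyene cyclisation and silyl-enol-ether-terminated cation–olefin cyclisation.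

**Step 5**
Reactants: 13 (4aR,5S,8aR)-5-hydroxy-5,8a-dimethyloctahydronaphthalene-2,6(1H,3H)-dione
Product: 15 (4aR,5S,6S,8aR)-5,6-dihydroxy-5,8a-dimethyloctahydronaphthalen-2(1H)-one, via alkoxyborohydride 14 (not isolated)
Conditions: Me4NBH(OAc)3, AcOH/MeCN, −20 °C
Reagents that add atoms: none
Why: Hydroxyl-directed (Evans–Saksena) reduction: ligand exchange with the tertiary C4–OH and internal hydride delivery reduce only the α-hydroxy ketone and leave C8=O alone, and hydride enters C3 axially from the α-face, anti to the axial 4β-methyl, giving the equatorial 3β-OH (3S) trans to the 4α-OH.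

**Step 6**
Reactants: 15 (4aR,5S,6S,8aR)-5,6-dihydroxy-5,8a-dimethyloctahydronaphthalen-2(1H)-one; 16 acetone
Product: 18 (3R,4aR,5S,6S,8aR)-5,6-dihydroxy-3-(2-hydroxypropan-2-yl)-5,8a-dimethyloctahydronaphthalen-2(1H)-one, via trilithium enolate 17 (not isolated)
Conditions: LDA (3.3 equiv), THF, −78 °C; 16, −78 °C; AcOH quench at −78 °C
Reagents that add atoms: none
Why: Directed aldol addition: after both hydroxyls are deprotonated, LDA removes H-7 and not the neopentylic H-9 next to quaternary C10, and the enolate adds to acetone; the new C7 centre (mainly the equatorial 7R epimer) does not matter because it becomes sp2 in step 8.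

**Step 7**
Reactants: 18 (3R,4aR,5S,6S,8aR)-5,6-dihydroxy-3-(2-hydroxypropan-2-yl)-5,8a-dimethyloctahydronaphthalen-2(1H)-one; 19 (2R)-2-methylbutanoic acid
Product: 21 (1S,2S,4aR,7R,8aR)-1-hydroxy-7-(2-hydroxypropan-2-yl)-1,4a-dimethyl-6-oxodecahydronaphthalen-2-yl (2R)-2-methylbutanoate, via O-acylisourea 20 (not isolated)
Conditions: 19 (1.5 equiv), DCC, DMAP (0.2 equiv), CH2Cl2, 0 → 23 °C
Reagents that add atoms: none
Why: Steglich esterification acylates only the secondary equatorial 3-OH, since both tertiary hydroxyls are inert under these conditions, and nothing present is basic enough to epimerise the α-centre of the acid.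

**Step 8**
Reactants: 21 (1S,2S,4aR,7R,8aR)-1-hydroxy-7-(2-hydroxypropan-2-yl)-1,4a-dimethyl-6-oxodecahydronaphthalen-2-yl (2R)-2-methylbutanoate
Product: 23 (1S,2S,4aR,8aR)-1-acetoxy-1,4a-dimethyl-6-oxo-7-(propan-2-ylidene)decahydronaphthalen-2-yl (2R)-2-methylbutanoate, via bis-acetate 22 (not isolated)
Conditions: Ac2O (5 equiv), TMSOTf (5 mol %), CH2Cl2, −20 °C; MeOH quench, concentrate; DBU (3 equiv), CH2Cl2, 23 °C
Reagents that add atoms: acetic anhydride CC(=O)OC(C)=O
Why: TMSOTf-catalysed acetylation of both tertiary alcohols, then E1cB elimination of the β-acetoxy ketone with DBU to the conjugated tetrasubstituted 7(11)-alkene; the C4 acetate has no β-carbonyl and stays, and no stereocentre is touched.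

## Compound list

1 | 2-(2-bromoethyl)-2-methyl-1,3-dioxolane | CC1(CCBr)OCCO1 | starting material
2 | methacrolein (2-methylprop-2-enal) | CC(=C)C=O | starting material
3 | [2-(2-methyl-1,3-dioxolan-2-yl)ethyl]magnesium bromide | CC1(CC[Mg]Br)OCCO1 | intermediate (not isolated)
4 | (±)-2-methyl-5-(2-methyl-1,3-dioxolan-2-yl)pent-1-en-3-ol | CC(=C)C(O)CCC1(C)OCCO1 | intermediate
5 | 3,3-dimethoxybutan-2-one | CC(=O)C(C)(OC)OC | starting material
6 | 3-methoxy-3-{[2-methyl-5-(2-methyl-1,3-dioxolan-2-yl)pent-1-en-3-yl]oxy}butan-2-one (mixed ketal, diastereomer mixture) | CC(=O)C(C)(OC)OC(CCC1(C)OCCO1)C(C)=C | intermediate (not isolated)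
7 | 3-{[2-methyl-5-(2-methyl-1,3-dioxolan-2-yl)pent-1-en-3-yl]oxy}but-3-en-2-one (allyl vinyl ether, racemic) | CC(=O)C(=C)OC(CCC1(C)OCCO1)C(C)=C | intermediate (not isolated)
8 | (E)-6-methyl-9-(2-methyl-1,3-dioxolan-2-yl)non-6-ene-2,3-dione | CC(=O)C(=O)CC/C(C)=C/CCC1(C)OCCO1 | intermediate (not isolated)
9 | (E)-6-methylundec-6-ene-2,3,10-trione | CC(=O)C(=O)CC/C(C)=C/CCC(C)=O | intermediate
10 | dilithium (E)-6-methyl-3-oxoundeca-1,6,10-triene-2,10-diolate (dione enolate regiochemistry immaterial) | [Li+].[Li+].C=C([O-])C(=O)CC/C(C)=C/CCC([O-])=C | intermediate (not isolated)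
11 | (E)-10-[(tert-butyldimethylsilyl)oxy]-6-methylundeca-6,10-diene-2,3-dione | CC(=O)C(=O)CC/C(C)=C/CCC(=C)O[Si](C)(C)C(C)(C)C | intermediate
12 | bicyclic C8 O-silyloxocarbenium / C4 alkoxide zwitterion (alkoxide copper-bound, drawn free) | O=C1CC[C@]2(C)CC(=[O+][Si](C)(C)C(C)(C)C)CC[C@H]2[C@]1(C)[O-] | intermediate (not isolated)
13 | (4aR,5S,8aR)-5-hydroxy-5,8a-dimethyloctahydronaphthalene-2,6(1H,3H)-dione (4α-hydroxy-3,8-dione) | O=C1CC[C@]2(C)CC(=O)CC[C@H]2[C@]1(C)O | intermediate
14 | tetramethylammonium diacetoxy(hydrido)borate of the C4–O of 13 | C[N+](C)(C)C.O=C1CC[C@]2(C)CC(=O)CC[C@H]2[C@]1(C)O[BH-](OC(C)=O)OC(C)=O | intermediate (not isolated)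
15 | (4aR,5S,6S,8aR)-5,6-dihydroxy-5,8a-dimethyloctahydronaphthalen-2(1H)-one (3β,4α-diol-8-one) | O[C@H]1CC[C@]2(C)CC(=O)CC[C@H]2[C@]1(C)O | intermediate
16 | acetone | CC(C)=O | starting material
17 | trilithium Δ7-enolate 3,4-dialkoxide of 15 | [Li+].[Li+].[Li+].[O-][C@H]1CC[C@]2(C)CC([O-])=CC[C@H]2[C@]1(C)[O-] | intermediate (not isolated)
18 | (3R,4aR,5S,6S,8aR)-5,6-dihydroxy-3-(2-hydroxypropan-2-yl)-5,8a-dimethyloctahydronaphthalen-2(1H)-one (major C7 epimer) | O[C@H]1CC[C@]2(C)CC(=O)[C@@H](C(C)(C)O)C[C@H]2[C@]1(C)O | intermediate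
19 | (2R)-2-methylbutanoic acid | CC[C@@H](C)C(=O)O | starting material
20 | O-[(2R)-2-methylbutanoyl]-N,N'-dicyclohexylisourea | CC[C@@H](C)C(=O)OC(=NC1CCCCC1)NC1CCCCC1 | intermediate (not isolated)
21 | (1S,2S,4aR,7R,8aR)-1-hydroxy-7-(2-hydroxypropan-2-yl)-1,4a-dimethyl-6-oxodecahydronaphthalen-2-yl (2R)-2-methylbutanoate | CC[C@@H](C)C(=O)O[C@H]1CC[C@]2(C)CC(=O)[C@@H](C(C)(C)O)C[C@H]2[C@]1(C)O | intermediate
22 | (1S,2S,4aR,7R,8aR)-1-acetoxy-7-(2-acetoxypropan-2-yl)-1,4a-dimethyl-6-oxodecahydronaphthalen-2-yl (2R)-2-methylbutanoate | CC[C@@H](C)C(=O)O[C@H]1CC[C@]2(C)CC(=O)[C@@H](C(C)(C)OC(C)=O)C[C@H]2[C@]1(C)OC(C)=O | intermediate (not isolated)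
23 | (1S,2S,4aR,8aR)-1-acetoxy-1,4a-dimethyl-6-oxo-7-(propan-2-ylidene)decahydronaphthalen-2-yl (2R)-2-methylbutanoate | CC[C@@H](C)C(=O)O[C@H]1CC[C@]2(C)CC(=O)C(=C(C)C)C[C@H]2[C@]1(C)OC(C)=O | target

## Step count and risks

Total steps: 8. Longest linear sequence: 8 (1 → 23).

**Step 4 (most likely to fail).** The catalytic bicyclisation is unprecedented in this exact form. The silyl enol ether could attack a chelated dione of another molecule (Mukaiyama aldol), be protodesilylated by HFIP, or the product α-hydroxy ketone could inhibit the copper. Fallback: set out from 11 and run the same chelated-dione cascade with a stoichiometric achiral Lewis acid (SnCl4, CH2Cl2, −78 °C, high dilution). This gives 13 together with its mirror image, the ent-hydroxy-dione F1. Steps 5 and 6 on the racemate give 15 with the ent-diol ketone F2 and 18 with the ent-aldol triol F3. Esterification with 19 as in step 7 then gives 21 and the diastereomeric ester F4, which are separated by chromatography or HPLC. The route is rejoined at 21, so stereocontrol moves from the catalyst to a resolution through the target's own chiral acyl group.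

**Step 3.** Mono-silylation relies on the dione enolate being much less reactive than the ketone enolate; over-silylation or dione self-condensation is possible. Fallback: set out from 9 and silylate both enolates on purpose (LiHMDS then LDA, TBSCl 2.3 equiv) to give the bis-silyl enol ether F5. Then cleave only the α-keto (acidic-enol) silyl ether with K2CO3/MeOH at 0 °C, which an isolated TBS enol ether survives. This comes back to the route at 11.

**Step 2.** Enol-ether formation from the α-keto ketal and Claisen rearrangement to a 1,2-dione at 130 °C may be low-yielding. Fallback: set out from 4 and use the orthoester Claisen (triethyl orthoacetate, EtCO2H, 138 °C) to the (E)-ester F6. Convert it with MeNH(OMe)·HCl/i-PrMgCl to the Weinreb amide F7, add 1-ethoxyvinyllithium to give the α-ethoxy enone F8, and hydrolyse enol ether and dioxolane together with 1 M HCl/THF. This comes back to the route at 9.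

## Further compounds

F1 | step 4 | (4aS,5R,8aS)-5-hydroxy-5,8a-dimethyloctahydronaphthalene-2,6(1H,3H)-dione | O=C1CC[C@@]2(C)CC(=O)CC[C@@H]2[C@@]1(C)O
F2 | step 4 | (4aS,5R,6R,8aS)-5,6-dihydroxy-5,8a-dimethyloctahydronaphthalen-2(1H)-one | O[C@@H]1CC[C@@]2(C)CC(=O)CC[C@@H]2[C@@]1(C)O
F3 | step 4 | (3S,4aS,5R,6R,8aS)-5,6-dihydroxy-3-(2-hydroxypropan-2-yl)-5,8a-dimethyloctahydronaphthalen-2(1H)-one | O[C@@H]1CC[C@@]2(C)CC(=O)[C@H](C(C)(C)O)C[C@@H]2[C@@]1(C)O
F4 | step 4 | (1R,2R,4aS,7S,8aS)-1-hydroxy-7-(2-hydroxypropan-2-yl)-1,4a-dimethyl-6-oxodecahydronaphthalen-2-yl (2R)-2-methylbutanoate | CC[C@@H](C)C(=O)O[C@@H]1CC[C@@]2(C)CC(=O)[C@H](C(C)(C)O)C[C@@H]2[C@@]1(C)O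
F5 | step 3 | (E)-2,10-bis[(tert-butyldimethylsilyl)oxy]-6-methylundeca-1,6,10-trien-3-one | C=C(O[Si](C)(C)C(C)(C)C)C(=O)CC/C(C)=C/CCC(=C)O[Si](C)(C)C(C)(C)C
F6 | step 2 | ethyl (E)-4-methyl-7-(2-methyl-1,3-dioxolan-2-yl)hept-4-enoate | CCOC(=O)CC/C(C)=C/CCC1(C)OCCO1
F7 | step 2 | (E)-N-methoxy-N,4-dimethyl-7-(2-methyl-1,3-dioxolan-2-yl)hept-4-enamide | CON(C)C(=O)CC/C(C)=C/CCC1(C)OCCO1
F8 | step 2 | (E)-2-ethoxy-6-methyl-9-(2-methyl-1,3-dioxolan-2-yl)nona-1,6-dien-3-one | CCOC(=C)C(=O)CC/C(C)=C/CCC1(C)OCCO1
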